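Ring B of this normal labdane (labdane numbering throughout) is a cyclohexene. Its C7=C8 alkene lies between C6 and C9 and faces the adjacent pair C5–C10, which is the imprint of a [4+2] union of a C6=C7–C8=C9 diene (C17 on C8, C11 on C9) with a C5=C10 alkene carrying C4, C1 and C20.
Cuts, in retrosynthetic order: the two acetates; a temporary C1 carbonyl is put back; C3–C4 (ring A); C4–C18, C4–C19 and C1–C2; C5–C6 and C9–C10 (ring B); C7–C8; C8–C17 and the C8–C9 link to a C9 aldehyde obtained from citronellol.
Forward: the C9–C16 chain is grown into the diene, and ring B is closed with the complete side chain and the C17 oxygen in place. Ring A is closed last by a radical C3–C4 bond formation between the arms on C10 and C5, then C1 is deoxygenated and the silyl ethers are exchanged for acetates.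
Stereochemistry: C13 is taken from (S)-citronellol. C5, C9 and C10 all arise in the cycloaddition (alkene geometry of both partners, formyl-exo topology, face chosen by a chiral boron cation), and the trans ring fusion follows from the trans C1/C4 arms.

Key step: step 8

TBS = tert-butyldimethylsilyl; α/β refer to the usual labdane drawing.
Assumption: the (S)-prolinol-derived boron cation is taken to leave open the C10-Re/C5-Re face of the bound 2-methyl enal, as its accepted binding model predicts.
Assumption: the C1 carbinol centre that exists before the enone stage, and again before the deoxygenation, is carried as an epimer mixture because C1 ends as CH2.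

Step 1
Reactants: 1 (S)-citronellol
Product: 2 (S)-citronellyl TBS ether
Conditions: TBSCl, imidazole, CH2Cl2, 0 °C → rt
Reagents that add atoms: tert-butyldimethylsilyl chloride, CC(C)(C)[Si](C)(C)Cl
Why: Standard imidazole-promoted silylation of a primary alcohol; the C13 stereocentre (S, from the chiral pool) is untouched and the TBS ether tolerates every step up to the final fluoride treatment.

Step 2
Reactants: 2 (S)-citronellyl TBS ether
Product: 4 (4S)-6-(TBSO)-4-methylhexanal, via secondary ozonide 3 (not isolated)
Conditions: O3, CH2Cl2, −78 °C; then Me2S, −78 °C → rt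
Reagents that add atoms: ozone, [O-][O+]=O
Why: Ozonolysis with reductive work-up cleaves the only alkene, the electron-rich trisubstituted C=C, to the aldehyde whose carbonyl carbon becomes C9, while the silyl ether and the remote stereocentre are inert.

Step 3
Reactants: 4 (4S)-6-(TBSO)-4-methylhexanal
Product: 5 (3S)-1-(TBSO)-3-methylhept-6-yne
Conditions: dimethyl (1-diazo-2-oxopropyl)phosphonate, K2CO3, MeOH, 0 °C → rt
Reagents that add atoms: dimethyl (1-diazo-2-oxopropyl)phosphonate, COP(=O)(OC)C(=[N+]=[N-])C(C)=O
Why: The Ohira–Bestmann (Seyferth–Gilbert type) homologation converts the unhindered aldehyde, which has no α-stereocentre, into the terminal alkyne under mild carbonate conditions and adds the carbon that becomes C8.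

Step 4
Reactants: 5 (3S)-1-(TBSO)-3-methylhept-6-yne
Product: 7 (6S)-8-(TBSO)-6-methyloct-2-yn-1-ol, via lithium acetylide 6 (not isolated)
Conditions: n-BuLi, THF, −78 °C; then (CH2O)n, −78 °C → rt; H2O
Reagents that add atoms: paraformaldehyde (reacts as formaldehyde), C=O
Why: Deprotonation of the terminal alkyne and 1,2-addition of the acetylide to formaldehyde is the standard hydroxymethylation and installs C17 at the alcohol oxidation level required in the target.

Step 5
Reactants: 7 (6S)-8-(TBSO)-6-methyloct-2-yn-1-ol
Product: 8 (6S)-1,8-bis(TBSO)-6-methyloct-2-yne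
Conditions: TBSCl, imidazole, CH2Cl2, 0 °C → rt
Reagents that add atoms: tert-butyldimethylsilyl chloride, CC(C)(C)[Si](C)(C)Cl
Why: Routine silylation masks the propargylic alcohol so that no protic site meets the tin hydride, the palladium catalyst or the boron cation later on, and it supplies the bulky silyloxymethyl branch that is wanted on C8 in step 8.

Step 6
Reactants: 8 (6S)-1,8-bis(TBSO)-6-methyloct-2-yne
Product: 9 (2E,6S)-1,8-bis(TBSO)-6-methyl-2-(tributylstannyl)oct-2-ene
Conditions: Bu3SnH (1.5 equiv), Mo(CO)3(CNtBu)3 (5 mol%), hydroquinone (cat.), THF, 55 °C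
Reagents that add atoms: tributyltin hydride, CCCC[SnH](CCCC)CCCC
Why: Molybdenum-catalysed syn-hydrostannation of propargylic ethers places tin on the alkyne carbon next to the C–O bond (C8) and hydrogen on C9 from the same side, which fixes C11 trans to tin and hence the alkene geometry needed for a reactive s-cis diene.

Step 7
Reactants: 9 (2E,6S)-1,8-bis(TBSO)-6-methyl-2-(tributylstannyl)oct-2-ene; 10 vinyl bromide
Product: 11 (3Z,7S)-9-(TBSO)-3-[(TBSO)methyl]-7-methylnona-1,3-diene (C11 trans to the vinyl group)
Conditions: Pd2(dba)3 (2.5 mol%), AsPh3 (10 mol%), 10 (1 M in THF, 3 equiv), NMP, 45 °C, sealed tube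
Reagents that add atoms: none
Why: Stille coupling of an alkenylstannane with a vinyl halide proceeds with retention at both sp2 carbons, so the vinyl group (C6=C7) takes the place of tin trans to C11, and the neutral conditions spare both silyl ethers.

Step 8
Reactants: 11 (3Z,7S)-9-(TBSO)-3-[(TBSO)methyl]-7-methylnona-1,3-diene; 12 ethyl (E)-3-methyl-4-oxobut-2-enoate
Product: 13 ring B adduct ethyl (1R,5S,6R)-4-[(TBSO)methyl]-5-[(3S)-5-(TBSO)-3-methylpentyl]-6-formyl-6-methylcyclohex-3-ene-1-carboxylate
Conditions: (S)-3,3-diphenyl-1-(o-tolyl)tetrahydro-1H,3H-pyrrolo[1,2-c][1,3,2]oxazaborole (20 mol%), HN(SO2CF3)2 (18 mol%), 12 (1.5 equiv), CH2Cl2, −78 → −40 °C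
Reagents that add atoms: none
Why: The N-protonated oxazaborolidine binds the formyl oxygen of 12 (B–O coordination backed by a formyl C–H···O contact), which lowers the LUMO and concentrates it on C5, so that a concerted but asynchronous [4+2] cycloaddition takes place in which C5–C6 runs ahead of C9–C10; the closest known reaction type is the chiral oxazaborolidinium-catalysed Diels–Alder reaction of 2-methyl-2-enals with substituted butadienes. Ring B closes in a single intermolecular [4+2] event, suprafacial on both partners, and the new alkene appears at C7=C8 with C17 and the whole side chain already attached. C5 relative to C10 is controlled by the E geometry of 12, which is carried over so that C4 (ester) and C1 (formyl) end up trans, the pattern of a trans ring fusion. C9 relative to C10 is controlled by the outside position of C11 on the diene combined with the formyl-exo, ester-endo transition state, which puts C11 cis to the C10 methyl group; this topology is expected because 2-methyl enals avoid the formyl-endo mode, the ester takes the endo overlap instead, and the silyloxymethyl branch on C8 leaves room underneath only for the small methyl group. The absolute configuration is controlled by the catalyst, whose aryl group covers one face of the bound s-trans enal so that the diene adds to the open C10-Re/C5-Re face. The step also needs regioselectivity (C9 to C10), which is secured by the C11 alkyl group on the diene terminus that makes C6 the nucleophilic end, whereas the oxygen-attenuated C17 branch is too weak a donor to reverse this.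

Step 9
Reactants: 13 ring B adduct
Product: 14 C1 allylic alcohol (formyl group of 13 converted into CH(OH)CH=CH2, C1 epimers)
Conditions: CH2=CHMgBr (1.2 equiv), THF, −78 → −20 °C; H2O
Reagents that add atoms: vinylmagnesium bromide, C=C[Mg]Br
Why: This is a chemoselective Grignard 1,2-addition in which the non-enolisable formyl group reacts far faster at low temperature than the hindered secondary ester, and the new C1 carbinol centre (either epimer) is erased in step 11.

Step 10
Reactants: 14 C1 allylic alcohol
Product: 15 diol (ester of 14 converted into C(CH3)2OH)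
Conditions: MeLi (6 equiv), Et2O/THF, −78 → 0 °C; H2O
Reagents that add atoms: methyllithium, [Li]C
Why: Double addition of methyllithium to the ester, after deprotonation of the C1 hydroxyl, gives the dimethylcarbinol that carries C18 and C19, and C5 is not at risk because its substituent already sits in the more stable equatorial position.

Step 11
Reactants: 15 diol
Product: 16 hydroxy enone (C1 vinyl ketone, C4 tertiary alcohol)
Conditions: Dess–Martin periodinane (1.3 equiv), CH2Cl2, 0 °C → rt
Reagents that add atoms: none
Why: Dess–Martin oxidation converts the secondary allylic alcohol into the vinyl ketone under near-neutral conditions, the tertiary alcohol cannot be oxidised, and the C1 epimers converge to one compound.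

Step 12
Reactants: 16 hydroxy enone
Product: 17 isopropenyl vinyl ketone (C5 bears C(CH3)=CH2, C10 bears CH3 and C(=O)CH=CH2)
Conditions: MeO2CN(−)SO2N(+)Et3 (Burgess reagent, 2 equiv), toluene, 50 °C
Reagents that add atoms: none
Why: Burgess dehydration (syn elimination of the sulfamate ester) should take a hydrogen from one of the two methyl groups, since the only other β-hydrogen, C5–H, is shielded by quaternary C10 and its loss would create a tetrasubstituted alkene with severe allylic strain, while the neutral reagent spares the vinyl ketone and the silyl ethers.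

Step 13
Reactants: 17 isopropenyl vinyl ketone
Product: 18 (5S,9S,10S,13S)-15,17-bis(TBSO)labd-7-en-1-one
Conditions: Fe(acac)3 (30 mol%), PhSiH3 (2.5 equiv), EtOH, 60 °C, 0.02 M
Reagents that add atoms: none
Why: In this Mukaiyama-type hydrogen atom transfer followed by an intramolecular Giese addition, the iron hydride delivers H to the CH2 end of the least hindered 1,1-disubstituted alkene, the tertiary C4 radical adds 6-endo to the terminal C3 of the vinyl ketone, and the α-keto radical is reduced and protonated, so that ring A closes on the trans-diequatorial arms as a trans-decalin with no new stereocentre while the hindered trisubstituted C7=C8 alkene reacts much more slowly.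

Step 14
Reactants: 18 15,17-bis(TBSO)labd-7-en-1-one
Product: 19 15,17-bis(TBSO)labd-7-en-1-ol (C1 epimers, equatorial alcohol expected to prevail)
Conditions: LiAlH4, Et2O, 0 °C; H2O
Reagents that add atoms: none
Why: Hydride reduction of the hindered C1 ketone with small, reactive LiAlH4 prepares the deoxygenation, and the carbinol configuration is irrelevant because C1 becomes a methylene group.

Step 15
Reactants: 19 15,17-bis(TBSO)labd-7-en-1-ol
Product: 22 O-[15,17-bis(TBSO)labd-7-en-1-yl] S-methyl dithiocarbonate, via sodium alkoxide 20 (not isolated), via sodium xanthate 21 (not isolated)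
Conditions: NaH, imidazole (cat.), THF, 0 °C → reflux; CS2, rt; MeI, rt
Reagents that add atoms: carbon disulfide, S=C=S; iodomethane, CI
Why: Xanthate formation (alkoxide, CS2, then S-methylation) works even for neopentyl-type secondary alcohols because the electrophile is small and linear, and nothing else in the molecule is acidic or electrophilic.

Step 16
Reactants: 22 O-[15,17-bis(TBSO)labd-7-en-1-yl] S-methyl dithiocarbonate
Product: 23 (5S,9R,10S,13S)-15,17-bis(TBSO)labd-7-ene
Conditions: Bu3SnH (2 equiv), 2,2'-azobis(isobutyronitrile) (cat.), toluene, 110 °C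
Reagents that add atoms: none
Why: In the Barton–McCombie deoxygenation the stannyl radical adds to the thiocarbonyl group and the released secondary C1 radical is quenched by Bu3SnH faster than it can reach the remote, hindered C7=C8 alkene, so no stereocentre is touched.

Step 17
Reactants: 23 15,17-bis(TBSO)labd-7-ene
Product: 24 (5S,9R,10S,13S)-labd-7-ene-15,17-diol
Conditions: Bu4NF (3 equiv), THF, rt
Reagents that add atoms: none
Why: Fluoride-mediated cleavage of both primary TBS ethers is driven by Si–F bond formation and leaves the trisubstituted alkene and all four stereocentres unchanged.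

Step 18
Reactants: 24 labd-7-ene-15,17-diol
Product: 25 (5S,9R,10S,13S)-labd-7-ene-15,17-diyl diacetate (target)
Conditions: Ac2O, pyridine, 4-(dimethylamino)pyridine (cat.), CH2Cl2, rt
Reagents that add atoms: acetic anhydride, CC(=O)OC(C)=O
Why: Nucleophile-catalysed acetylation of the two primary alcohols (one allylic, one saturated) proceeds without ionisation of the allylic position and delivers the target.

Compound list
1 | (S)-citronellol, (3S)-3,7-dimethyloct-6-en-1-ol | C[C@@H](CCC=C(C)C)CCO | starting material
2 | (S)-citronellyl TBS ether, tert-butyl{[(3S)-3,7-dimethyloct-6-en-1-yl]oxy}dimethylsilane | C[C@@H](CCC=C(C)C)CCO[Si](C)(C)C(C)(C)C | intermediate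
3 | secondary ozonide, 3-[(3S)-5-(TBSO)-3-methylpentyl]-5,5-dimethyl-1,2,4-trioxolane (ring CH epimers) | C[C@@H](CCC1OOC(C)(C)O1)CCO[Si](C)(C)C(C)(C)C | intermediate
4 | (4S)-6-(TBSO)-4-methylhexanal | C[C@@H](CCC=O)CCO[Si](C)(C)C(C)(C)C | intermediate
5 | (3S)-1-(TBSO)-3-methylhept-6-yne | C[C@@H](CCC#C)CCO[Si](C)(C)C(C)(C)C | intermediate
6 | lithium acetylide of 5 | C[C@@H](CCC#C[Li])CCO[Si](C)(C)C(C)(C)C | intermediate
7 | (6S)-8-(TBSO)-6-methyloct-2-yn-1-ol | C[C@@H](CCC#CCO)CCO[Si](C)(C)C(C)(C)C | intermediate
8 | (6S)-1,8-bis(TBSO)-6-methyloct-2-yne | C[C@@H](CCC#CCO[Si](C)(C)C(C)(C)C)CCO[Si](C)(C)C(C)(C)C | intermediate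
9 | (2E,6S)-1,8-bis(TBSO)-6-methyl-2-(tributylstannyl)oct-2-ene (Sn on C8, trans to C11) | CCCC[Sn](CCCC)(CCCC)/C(CO[Si](C)(C)C(C)(C)C)=C/CC[C@H](C)CCO[Si](C)(C)C(C)(C)C | intermediate
10 | vinyl bromide | C=CBr | starting material
11 | (3Z,7S)-9-(TBSO)-3-[(TBSO)methyl]-7-methylnona-1,3-diene (C11 trans to the vinyl group) | C=C/C(CO[Si](C)(C)C(C)(C)C)=C/CC[C@H](C)CCO[Si](C)(C)C(C)(C)C | intermediate
12 | ethyl (E)-3-methyl-4-oxobut-2-enoate | CCOC(=O)/C=C(\C)C=O | starting material
13 | ring B adduct, ethyl (1R,5S,6R)-4-[(TBSO)methyl]-5-[(3S)-5-(TBSO)-3-methylpentyl]-6-formyl-6-methylcyclohex-3-ene-1-carboxylate (5α-H, 9α-H, 10β-CH3; C1 = CHO, C4 = CO2Et) | CC(C)(C)[Si](C)(C)OCC[C@@H](C)CC[C@H]1C(CO[Si](C)(C)C(C)(C)C)=CC[C@@H](C(=O)OCC)[C@]1(C)C=O | intermediate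
14 | C1 allylic alcohol, ethyl (1R,5S,6R)-4-[(TBSO)methyl]-5-[(3S)-5-(TBSO)-3-methylpentyl]-6-(1-hydroxyprop-2-en-1-yl)-6-methylcyclohex-3-ene-1-carboxylate (C1 epimers) | CC(C)(C)[Si](C)(C)OCC[C@@H](C)CC[C@H]1C(CO[Si](C)(C)C(C)(C)C)=CC[C@@H](C(=O)OCC)[C@]1(C)C(O)C=C | intermediate
15 | diol: ring B as in 13, C5 bears C(CH3)2OH, C10 bears CH3 and CH(OH)CH=CH2 (C1 epimers; 5α-H, 9α-H, 10β-CH3, 13S) | CC(C)(C)[Si](C)(C)OCC[C@@H](C)CC[C@H]1C(CO[Si](C)(C)C(C)(C)C)=CC[C@@H](C(C)(C)O)[C@]1(C)C(O)C=C | intermediate
16 | hydroxy enone: as 15 with C10 bearing C(=O)CH=CH2 | CC(C)(C)[Si](C)(C)OCC[C@@H](C)CC[C@H]1C(CO[Si](C)(C)C(C)(C)C)=CC[C@@H](C(C)(C)O)[C@]1(C)C(=O)C=C | intermediate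
17 | isopropenyl vinyl ketone: as 16 with C5 bearing C(CH3)=CH2 | CC(C)(C)[Si](C)(C)OCC[C@@H](C)CC[C@H]1C(CO[Si](C)(C)C(C)(C)C)=CC[C@@H](C(C)=C)[C@]1(C)C(=O)C=C | intermediate
18 | (5S,9S,10S,13S)-15,17-bis(TBSO)labd-7-en-1-one (trans-decalin) | CC(C)(C)[Si](C)(C)OCC[C@@H](C)CC[C@H]1C(CO[Si](C)(C)C(C)(C)C)=CC[C@H]2C(C)(C)CCC(=O)[C@]12C | intermediate
19 | 15,17-bis(TBSO)labd-7-en-1-ol (C1 epimers; other centres as in 18) | CC(C)(C)[Si](C)(C)OCC[C@@H](C)CC[C@H]1C(CO[Si](C)(C)C(C)(C)C)=CC[C@H]2C(C)(C)CCC(O)[C@]12C | intermediate
20 | sodium alkoxide of 19 | CC(C)(C)[Si](C)(C)OCC[C@@H](C)CC[C@H]1C(CO[Si](C)(C)C(C)(C)C)=CC[C@H]2C(C)(C)CCC([O-])[C@]12C.[Na+] | intermediate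
21 | sodium O-[15,17-bis(TBSO)labd-7-en-1-yl] dithiocarbonate | CC(C)(C)[Si](C)(C)OCC[C@@H](C)CC[C@H]1C(CO[Si](C)(C)C(C)(C)C)=CC[C@H]2C(C)(C)CCC(OC(=S)[S-])[C@]12C.[Na+] | intermediate
22 | O-[15,17-bis(TBSO)labd-7-en-1-yl] S-methyl dithiocarbonate | CC(C)(C)[Si](C)(C)OCC[C@@H](C)CC[C@H]1C(CO[Si](C)(C)C(C)(C)C)=CC[C@H]2C(C)(C)CCC(OC(=S)SC)[C@]12C | intermediate
23 | (5S,9R,10S,13S)-15,17-bis(TBSO)labd-7-ene | CC(C)(C)[Si](C)(C)OCC[C@@H](C)CC[C@H]1C(CO[Si](C)(C)C(C)(C)C)=CC[C@H]2C(C)(C)CCC[C@]12C | intermediate
24 | (5S,9R,10S,13S)-labd-7-ene-15,17-diol | OCC[C@@H](C)CC[C@H]1C(CO)=CC[C@H]2C(C)(C)CCC[C@]12C | intermediate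
25 | (5S,9R,10S,13S)-labd-7-ene-15,17-diyl diacetate, CNP0294037.1 | CC(=O)OCC[C@@H](C)CC[C@H]1C(COC(C)=O)=CC[C@H]2C(C)(C)CCC[C@]12C | target

Total step count: 18. Longest linear sequence: 18 steps, from 1 to 25 (10 and 12 are purchased and enter directly).

Steps most likely to fail

1. Step 8. The cycloaddition may leak into the other regiochemical mode (C9 bonding to C5), because the C17 branch on C8 pulls against the directing effect of C11. The reaction may also be too slow at the temperature where the boron cation still discriminates faces and topologies, so that acid-induced decay of the diene competes.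
The fallback keeps the same two bonds but adds a removable donor on C7. It sets out from 9 and returns at 13.
- Acylative Stille coupling of 9 with acetyl chloride (PdCl2(PPh3)2 cat., THF, 50 °C) should give, with retention, the methyl enone F1.
- Soft enolisation at the methyl group (i-Pr3SiOSO2CF3, Et3N, CH2Cl2, 0 °C) should give the 2-silyloxy diene F2, in which the C7 oxygen donor and C11 both raise the coefficient at C6 and the diene becomes much more nucleophilic.
- Cycloaddition with 12 under the same boron cation should give the silyl enol ether adduct F3.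
- Regiospecific exchange of silicon for triflate (CsF, PhN(SO2CF3)2, DME, rt) should give the enol triflate F4.
- Palladium-catalysed formate reduction (Pd(OAc)2, PPh3, HCO2H, Et3N, DMF, 60 °C) replaces the triflate by hydrogen and delivers 13.

2. Step 13. Hydrogen atom transfer to the C7=C8 alkene may compete. The tertiary radical or the vinyl ketone may also be reduced before the 6-endo closure, and any unselective elimination in step 12 would feed the wrong alkene into this step.
The fallback generates the same C4 radical from the C–O bond instead of from an alkene. It sets out from 16, bypasses 17 and returns at 18.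
- Acylation of the tertiary alcohol with 1,3-dioxoisoindolin-2-yl 2-chloro-2-oxoacetate (Et3N, 4-(dimethylaminopyridine) cat., CH2Cl2) should give the N-phthalimidoyl oxalate F5, used crude.
- Visible-light reduction (Ru(bpy)3(PF6)2 cat., diethyl Hantzsch ester, i-Pr2NEt·HBF4, THF/CH2Cl2, blue LEDs, rt) fragments it to the tertiary radical.
- The radical closes onto C3 of the vinyl ketone, and hydrogen transfer from the Hantzsch ester gives 18.

3. Step 6. Tin may also be delivered to C9, because both flanks of the internal alkyne are CH2 groups. The allylic stannane may further suffer protodestannylation during purification.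
The fallback builds the trisubstituted alkene by olefination instead of alkyne hydrometalation. It sets out from 4 and returns at 11.
- Still–Gennari-type Horner–Wadsworth–Emmons reaction of 4 with methyl bromo[bis(2,2,2-trifluoroethoxy)phosphoryl]acetate (t-BuOK, 18-crown-6, THF, −78 °C) should give the bromo enoate F6, with the chain cis to the ester and trans to bromine.
- Reduction with i-Bu2AlH (CH2Cl2, −78 °C) should give the bromo allylic alcohol F7.
- Silylation (TBSCl, imidazole) should give the alkenyl bromide F8.
- Stille coupling with tributyl(vinyl)stannane (Pd(PPh3)4 cat., toluene, 90 °C) replaces bromine by vinyl with retention and delivers 11.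

Further compounds
F1 | step 8 | (3E,7S)-9-(TBSO)-3-[(TBSO)methyl]-7-methylnon-3-en-2-one | CC(=O)/C(CO[Si](C)(C)C(C)(C)C)=C/CC[C@H](C)CCO[Si](C)(C)C(C)(C)C
F2 | step 8 | (3E,7S)-9-(TBSO)-3-[(TBSO)methyl]-7-methyl-2-(triisopropylsilyloxy)nona-1,3-diene | C=C(O[Si](C(C)C)(C(C)C)C(C)C)/C(CO[Si](C)(C)C(C)(C)C)=C/CC[C@H](C)CCO[Si](C)(C)C(C)(C)C
F3 | step 8 | C7 triisopropylsilyl enol ether analogue of 13 | CC(C)(C)[Si](C)(C)OCC[C@@H](C)CC[C@H]1C(CO[Si](C)(C)C(C)(C)C)=C(O[Si](C(C)C)(C(C)C)C(C)C)C[C@@H](C(=O)OCC)[C@]1(C)C=O
F4 | step 8 | C7 enol triflate analogue of 13 | CC(C)(C)[Si](C)(C)OCC[C@@H](C)CC[C@H]1C(CO[Si](C)(C)C(C)(C)C)=C(OS(=O)(=O)C(F)(F)F)C[C@@H](C(=O)OCC)[C@]1(C)C=O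
F5 | step 13 | N-phthalimidoyl oxalate of the C4 tertiary alcohol of 16 | CC(C)(C)[Si](C)(C)OCC[C@@H](C)CC[C@H]1C(CO[Si](C)(C)C(C)(C)C)=CC[C@@H](C(C)(C)OC(=O)C(=O)ON2C(=O)c3ccccc3C2=O)[C@]1(C)C(=O)C=C
F6 | step 6 | methyl (2E,6S)-2-bromo-8-(TBSO)-6-methyloct-2-enoate | Br/C(C(=O)OC)=C/CC[C@H](C)CCO[Si](C)(C)C(C)(C)C
F7 | step 6 | (2E,6S)-2-bromo-8-(TBSO)-6-methyloct-2-en-1-ol | Br/C(CO)=C/CC[C@H](C)CCO[Si](C)(C)C(C)(C)C
F8 | step 6 | (2E,6S)-2-bromo-1,8-bis(TBSO)-6-methyloct-2-ene | Br/C(CO[Si](C)(C)C(C)(C)C)=C/CC[C@H](C)CCO[Si](C)(C)C(C)(C)C
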